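The numbers of this flask come from no measurement; the rest is arithmetic.

- The constants set three tendencies: 0.00274 min⁻¹ gives Z a half-life of 4.2 h in its decay to Q, 916 M⁻¹ lets Z hold X as Z.X, with 150 bound per free X at the full charge of Z, and 0.596 lets free X turn D back into G through G + Z ⇌ D + X.

all flasks: L 20.5 mM
- Saturday's: G 41 mM; Z 164 mM; time 20 h; everything together in a closed stirred flask, run for 20 h
- Monday's: G 41 mM; Z 164 mM (fed, over 10.0 h); time 20 h; all but Z at the start; Z goes in evenly over 10.0 h, the run ends at 20 h
- Thursday's: G 41 mM (fed, over 10.0 h); Z 164 mM; time 20 h; all but G at the start; G goes in evenly over 10.0 h, the run ends at 20 h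
- Tuesday's: G 41 mM; Z 164 mM; a single well-mixed tank run continuously and read at steady state, 20 h in it on average

* the set-up with the highest amount of D at the outlet or at the end, in percent of the G put in ("none" if the first two lie within 2 percentage points) (Saturday's / Monday's / Thursday's / Tuesday's / none)
* amount of D at the outlet or at the end, in percent of the G put in, Saturday's
* amount of D at the outlet or at the end, in percent of the G put in, Monday's
* amount of D at the outlet or at the end, in percent of the G put in, Thursday's
* amount of D at the outlet or at the end, in percent of the G put in, Tuesday's

- for X the Z.X is counted in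
- the stated concentrations are those of everything mixed, before any reaction; amounts are the same in each set-up
- the feed brings no volume worth counting
- run time (Saturday's): 20 h

- One X molecule formed from G comes to a fork: L, a stoichiometric scavenger, traps X one for one as L.X up to 20.5 mM, and beyond that X stays free or sits on Z as Z.X, so turning the 41 mM of G into D takes one Z per G in step one plus about one Z per X beyond L, a need of 61.5 mM.
- Monday's and Thursday's flasks look nearly the same, with equal charges, but the feed differs, so the useful measure is the reserve, meaning the Z that decay taken by itself leaves when the feed ends.
- In Thursday's flask decay taken by itself runs the whole Z charge through 2.37 half-lives, which gives 31.7 mM, whereas Monday's late-fed Z is younger, which gives 80.5 mM.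
- My reckoning stops at an order: Thursday's reserve covers the need 0.515 times against 1.31 for Monday's, so Monday's should end higher than Thursday's; these covers are estimates, not bounds, since Z spent in step one or held as Z.X no longer feeds step two, and I give no percentages.
- The forecast also puts Monday's above Thursday's, naming Monday's as best with 87%, 90%, 78% and 86% for Saturday's, Monday's, Thursday's and Tuesday's, on the ground that “feeding G lets much of the Z decay before it is used, which hurts Thursday's”.
- The simulation gives 85.0%, 92.2%, 73.0% and 86.0% in that order, so Monday's is best, and the forecast for Thursday's stands 5 percentage points too high.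

    G + Z ⇌ D + X (K1 = 0.596, k1 = 0.262 M⁻¹ min⁻¹)
    Z → Q (k2 = 0.00274 min⁻¹)
    L + X → L.X (k3 = 13.5 M⁻¹ min⁻¹)
    Z + X ⇌ Z.X, settled at all times (K4 = 916 M⁻¹)

- Feeding 100 mM of G into Thursday's flask raises the need to 180 mM, more than the whole 164 mM of Z, while the reserve stays 31.7 mM, so cover falls to 0.176; at 20.0 h that flask holds 20.4 mM of Z.X beside 20.5 mM of L.X and 4.19 mM of free X, with G at 54.9% and D at 45.1%.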